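**Retrosynthetic overview**
- The end game is desilylation, 7-O-prenylation and removal of a 7-O-isopropyl group, which leads back to a 5-hydroxy-7-isopropoxy-8-methoxyflavone with a silyl ether at 4'-O.
- Ring A (C4a, C5, C6, C7, C8, C8a) carries oxygens at C5 and C8 para to each other, with O at C7 and H at C6 between them. This is the pattern a semisquarate-derived 4-methoxy-4-vinylcyclobutenone delivers, so ring A is made last by forming C5–C4a in a thermal ring opening/6π closure onto a preformed 4-pyranone.
- The cyclobutenone precursor comes from C8–C8a bond formation: a 6-lithiated 2-aryl-3-methoxy-4-pyranone adds to isopropyl semisquarate (from diisopropyl squarate), and the carbinol is O-methylated.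
- Ring C is bought as 3-hydroxy-4H-pyran-4-one; ring B is attached by Suzuki coupling of its 2-bromo-3-methoxy derivative with a silyl-protected guaiacyl boronate.
- Ring order: B and C are preformed and joined, and A is closed last.

Key step: step 9

Remark on the chemistry: the target has no stereocentre and its only non-aromatic double bond carries two identical methyl groups, so it is achiral and no stereocontrol is needed. The stereocentres of 8, 11, 12 and 14 form racemic and are removed later in the route.

**Route**

Step 1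
Reactants: 1 2-methoxy-4-(4,4,5,5-tetramethyl-1,3,2-dioxaborolan-2-yl)phenol
Product: 2 triisopropyl[2-methoxy-4-(4,4,5,5-tetramethyl-1,3,2-dioxaborolan-2-yl)phenoxy]silane
Conditions: TIPSCl, imidazole, DMF, rt
Reagents that add atoms: triisopropylsilyl chloride, CC(C)[Si](Cl)(C(C)C)C(C)C
Why: Imidazole-promoted O-silylation of the phenol; the pinacol boronate is inert to these conditions and the bulky silyl ether should survive the later base, organolithium and heat.

Step 2
Reactants: 3 3-hydroxy-4H-pyran-4-one (pyromeconic acid)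
Product: 4 2-bromo-3-hydroxy-4H-pyran-4-one
Conditions: NBS (1.0 equiv), MeCN, 0 °C to rt
Reagents that add atoms: N-bromosuccinimide, O=C1CCC(=O)N1Br
Why: Electrophilic bromination of the enolic 3-hydroxy-4-pyranone at C2, the β-carbon of the enol next to the ring oxygen, which is the position where this ring also undergoes hydroxymethylation and Mannich substitution.

Step 3
Reactants: 4 2-bromo-3-hydroxy-4H-pyran-4-one
Product: 5 2-bromo-3-methoxy-4H-pyran-4-one
Conditions: Me2SO4, K2CO3, acetone, 50 °C
Reagents that add atoms: dimethyl sulfate, COS(=O)(=O)OC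
Why: Williamson-type O-methylation of the acidic enolic hydroxyl; carbonate is too weak a nucleophile to displace the C2 bromide and the pyranone carbonyl is not alkylated.

Step 4
Reactants: 5 2-bromo-3-methoxy-4H-pyran-4-one, 2 triisopropyl[2-methoxy-4-(4,4,5,5-tetramethyl-1,3,2-dioxaborolan-2-yl)phenoxy]silane
Product: 6 3-methoxy-2-(3-methoxy-4-triisopropylsilyloxyphenyl)-4H-pyran-4-one
Conditions: Pd(dppf)Cl2 (5 mol%), K3PO4, 1,4-dioxane/H2O (10:1), 70 °C
Reagents that add atoms: none
Why: Suzuki–Miyaura coupling; the C2–Br bond is a vinylogous acyl bromide and should add readily to Pd(0), and the aryl triisopropylsilyl ether should tolerate phosphate at this temperature.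

Step 5
Reactants: 7 diisopropyl squarate (3,4-diisopropoxycyclobut-3-ene-1,2-dione)
Product: 8 4-hydroxy-2,3-diisopropoxycyclobut-2-en-1-one (racemic)
Conditions: LiAlH(OtBu)3 (1.0 equiv), THF, −78 to 0 °C; aq. NH4Cl
Reagents that add atoms: none
Why: 1,2-Reduction of one squarate carbonyl by a bulky, mild hydride that should stop at the mono-adduct; the new carbinol centre is racemic and is removed in step 6.

Step 6
Reactants: 8 4-hydroxy-2,3-diisopropoxycyclobut-2-en-1-one (racemic)
Product: 9 3-isopropoxycyclobut-3-ene-1,2-dione (isopropyl semisquarate)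
Conditions: conc. HCl (cat.), CH2Cl2, rt
Reagents that add atoms: none
Why: Acid-catalysed allylic transposition: ionisation of the carbinol gives an oxocarbenium ion at the α-isopropoxy carbon, water re-adds there and isopropanol is lost, giving the cyclobutenedione with H on the ring double bond.

Step 7
Reactants: 6 3-methoxy-2-(3-methoxy-4-triisopropylsilyloxyphenyl)-4H-pyran-4-one, 9 3-isopropoxycyclobut-3-ene-1,2-dione
Product: 11 4-hydroxy-3-isopropoxy-4-[5-methoxy-6-(3-methoxy-4-triisopropylsilyloxyphenyl)-4-oxo-4H-pyran-2-yl]cyclobut-2-en-1-one (racemic), via 6-lithiopyranone 10 (not isolated)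
Conditions: LiTMP (1.1 equiv; from TMPH, n-BuLi), THF, −78 °C, 20 min; cannulate into 9 (1.3 equiv), THF, −78 °C; aq. NH4Cl at −78 °C
Reagents that add atoms: none
Why: Deprotonative lithiation of the vinylic C6–H next to the ring oxygen (the reaction type of C2-lithiation of chromones), then 1,2-addition to the semisquarate carbonyl that is not deactivated as a vinylogous ester, which places OiPr and H where flavone C7–O and C6–H are needed; the carbinol centre forms racemic and is erased in step 9.

Step 8
Reactants: 11 4-hydroxy-3-isopropoxy-4-[5-methoxy-6-(3-methoxy-4-triisopropylsilyloxyphenyl)-4-oxo-4H-pyran-2-yl]cyclobut-2-en-1-one (racemic)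
Product: 12 3-isopropoxy-4-methoxy-4-[5-methoxy-6-(3-methoxy-4-triisopropylsilyloxyphenyl)-4-oxo-4H-pyran-2-yl]cyclobut-2-en-1-one (racemic)
Conditions: MeI (excess), Ag2O, MeCN, rt, dark
Reagents that add atoms: iodomethane, CI
Why: Purdie methylation of the tertiary carbinol under nearly neutral conditions, which should avoid base-induced opening of the hydroxycyclobutenone and the O-methylation of the pyranone carbonyl that methyl triflate would cause.

Step 9
Reactants: 12 3-isopropoxy-4-methoxy-4-[5-methoxy-6-(3-methoxy-4-triisopropylsilyloxyphenyl)-4-oxo-4H-pyran-2-yl]cyclobut-2-en-1-one (racemic)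
Product: 15 5-hydroxy-7-isopropoxy-3,8-dimethoxy-2-(3-methoxy-4-triisopropylsilyloxyphenyl)-4H-chromen-4-one, via dienylketene 13 (not isolated), via 4a-H dienone 14 (not isolated)
Conditions: degassed toluene (0.02 M), 110 °C, argon
Reagents that add atoms: none
Why: Heating should open the cyclobutenone by conrotatory 4π cleavage of its C1–C4 bond to dienylketene 13; a thermal 6π electrocyclisation across the ketene C=C, the enol-ether C=C and the pyranone C=C then joins the ketene carbon to the pyranyl C3–H carbon (flavone C5–C4a) to give dienone 14, whose 4a-H moves to oxygen to give the chelated 5-phenol. The closest known reaction type is the Moore rearrangement of squarate-derived 4-aryl-, 4-heteroaryl- and 4-alkenyl-4-alkoxycyclobutenones to mono-O-protected hydroquinones. Ring A closes in the disrotatory 6π electrocyclic mode, with the electrophilic ketene carbon meeting the pyranone carbon α to the carbonyl, which is the nucleophilic end of the vinylogous ester. No stereocentre remains, because the racemic carbinol carbon becomes aromatic C8 and the transient C4a centre of 14 is lost on enolisation. The step needs torquoselectivity, which the methoxy donor should supply by rotating outward and turning the pyranone inward (Z-ketene), and it has a single closure site because the other neighbour of the pyranyl carbon is the ring oxygen. The C5-OH/C6-H/C7-O/C8-OMe pattern is already fixed by step 7, and the O-methyl cap excludes furanone formation by hydroxyl attack on the ketene.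

Step 10
Reactants: 15 5-hydroxy-7-isopropoxy-3,8-dimethoxy-2-(3-methoxy-4-triisopropylsilyloxyphenyl)-4H-chromen-4-one
Product: 16 5,7-dihydroxy-3,8-dimethoxy-2-(3-methoxy-4-triisopropylsilyloxyphenyl)-4H-chromen-4-one
Conditions: BCl3 (2.5 equiv), CH2Cl2, −78 to −20 °C; MeOH, aq. NaHCO3
Reagents that add atoms: none
Why: Boron trichloride dealkylation, which should cleave the secondary isopropyl aryl ether much faster than the methyl ethers; one equivalent is held in the 5-O/4-C=O chelate, which shields the 3-methoxy group, and the hindered aryl silyl ether should survive at low temperature.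

Step 11
Reactants: 16 5,7-dihydroxy-3,8-dimethoxy-2-(3-methoxy-4-triisopropylsilyloxyphenyl)-4H-chromen-4-one
Product: 17 5-hydroxy-3,8-dimethoxy-2-(3-methoxy-4-triisopropylsilyloxyphenyl)-7-(3-methylbut-2-enyloxy)-4H-chromen-4-one
Conditions: prenyl bromide (1.2 equiv), K2CO3, acetone, rt to 40 °C
Reagents that add atoms: 1-bromo-3-methylbut-2-ene (prenyl bromide), CC(C)=CCBr
Why: Williamson etherification of the acidic 7-OH; the 5-OH is hydrogen-bonded to the C4 carbonyl and should not react with carbonate in acetone.

Step 12
Reactants: 17 5-hydroxy-3,8-dimethoxy-2-(3-methoxy-4-triisopropylsilyloxyphenyl)-7-(3-methylbut-2-enyloxy)-4H-chromen-4-one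
Product: 18 5,4'-dihydroxy-3,8,3'-trimethoxy-7-prenyloxyflavone (target)
Conditions: TBAF (1.1 equiv), AcOH (1.1 equiv), THF, 0 °C
Reagents that add atoms: none
Why: Fluoride-driven cleavage of the aryl silyl ether; acetic acid buffering keeps the medium nearly neutral, so the prenyl ether and the methyl ethers should be untouched.

**Compound list**
1 | 2-methoxy-4-(4,4,5,5-tetramethyl-1,3,2-dioxaborolan-2-yl)phenol | COc1cc(B2OC(C)(C)C(C)(C)O2)ccc1O | starting material
2 | triisopropyl[2-methoxy-4-(4,4,5,5-tetramethyl-1,3,2-dioxaborolan-2-yl)phenoxy]silane | COc1cc(B2OC(C)(C)C(C)(C)O2)ccc1O[Si](C(C)C)(C(C)C)C(C)C | intermediate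
3 | 3-hydroxy-4H-pyran-4-one (pyromeconic acid) | O=c1ccocc1O | starting material
4 | 2-bromo-3-hydroxy-4H-pyran-4-one | O=c1ccoc(Br)c1O | intermediate
5 | 2-bromo-3-methoxy-4H-pyran-4-one | COc1c(Br)occc1=O | intermediate
6 | 3-methoxy-2-(3-methoxy-4-triisopropylsilyloxyphenyl)-4H-pyran-4-one | COc1cc(-c2occc(=O)c2OC)ccc1O[Si](C(C)C)(C(C)C)C(C)C | intermediate
7 | diisopropyl squarate (3,4-diisopropoxycyclobut-3-ene-1,2-dione) | CC(C)OC1=C(OC(C)C)C(=O)C1=O | starting material
8 | 4-hydroxy-2,3-diisopropoxycyclobut-2-en-1-one (racemic) | CC(C)OC1=C(OC(C)C)C(O)C1=O | intermediate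
9 | 3-isopropoxycyclobut-3-ene-1,2-dione (isopropyl semisquarate) | CC(C)OC1=CC(=O)C1=O | intermediate
10 | 6-lithio-3-methoxy-2-(3-methoxy-4-triisopropylsilyloxyphenyl)-4H-pyran-4-one (formed in the flask, not isolated) | COc1cc(-c2oc([Li])cc(=O)c2OC)ccc1O[Si](C(C)C)(C(C)C)C(C)C | intermediate
11 | 4-hydroxy-3-isopropoxy-4-[5-methoxy-6-(3-methoxy-4-triisopropylsilyloxyphenyl)-4-oxo-4H-pyran-2-yl]cyclobut-2-en-1-one (racemic) | COc1cc(-c2oc(C3(O)C(OC(C)C)=CC3=O)cc(=O)c2OC)ccc1O[Si](C(C)C)(C(C)C)C(C)C | intermediate
12 | 3-isopropoxy-4-methoxy-4-[5-methoxy-6-(3-methoxy-4-triisopropylsilyloxyphenyl)-4-oxo-4H-pyran-2-yl]cyclobut-2-en-1-one (racemic) | COc1cc(-c2oc(C3(OC)C(OC(C)C)=CC3=O)cc(=O)c2OC)ccc1O[Si](C(C)C)(C(C)C)C(C)C | intermediate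
13 | dienylketene with the ketenyl CH and the pyranonyl group cis on the enol-ether double bond (formed in the flask, not isolated) | O=C=C/C(OC(C)C)=C(OC)\c1cc(=O)c(OC)c(-c2ccc(O[Si](C(C)C)(C(C)C)C(C)C)c(OC)c2)o1 | intermediate
14 | 7-isopropoxy-3,8-dimethoxy-2-(3-methoxy-4-triisopropylsilyloxyphenyl)-4aH-chromene-4,5-dione (racemic, formed in the flask, not isolated) | O=C1C=C(OC(C)C)C(OC)=C2OC(c3ccc(O[Si](C(C)C)(C(C)C)C(C)C)c(OC)c3)=C(OC)C(=O)C12 | intermediate
15 | 5-hydroxy-7-isopropoxy-3,8-dimethoxy-2-(3-methoxy-4-triisopropylsilyloxyphenyl)-4H-chromen-4-one | COc1cc(-c2oc3c(OC)c(OC(C)C)cc(O)c3c(=O)c2OC)ccc1O[Si](C(C)C)(C(C)C)C(C)C | intermediate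
16 | 5,7-dihydroxy-3,8-dimethoxy-2-(3-methoxy-4-triisopropylsilyloxyphenyl)-4H-chromen-4-one | COc1cc(-c2oc3c(OC)c(O)cc(O)c3c(=O)c2OC)ccc1O[Si](C(C)C)(C(C)C)C(C)C | intermediate
17 | 5-hydroxy-3,8-dimethoxy-2-(3-methoxy-4-triisopropylsilyloxyphenyl)-7-(3-methylbut-2-enyloxy)-4H-chromen-4-one | COc1cc(-c2oc3c(OC)c(OCC=C(C)C)cc(O)c3c(=O)c2OC)ccc1O[Si](C(C)C)(C(C)C)C(C)C | intermediate
18 | 5,4'-dihydroxy-3,8,3'-trimethoxy-7-prenyloxyflavone | COc1cc(-c2oc3c(OC)c(OCC=C(C)C)cc(O)c3c(=O)c2OC)ccc1O | target

**Step count and risks**
Total step count: 12. Longest linear sequence: 9 steps (steps 2, 3, 4, 7, 8, 9, 10, 11, 12, from 3).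

Steps most likely to fail:

1. Step 7. The lithiated pyranone may add to a second pyranone molecule before it meets the electrophile, metalation may occur in part at the carbon α to the carbonyl (followed by ring opening), or the organolithium may attack the unsubstituted vinyl carbon of the semisquarate in a conjugate sense. The fallback sets out from 6 and returns at 11, and it generates the nucleophile by halogen–metal exchange instead of deprotonation. Zincation of 6 with the Lewis-acid-free amide base TMPZnCl·LiCl (THF, 25 °C), which tolerates the ketone, should give [5-methoxy-6-(3-methoxy-4-triisopropylsilyloxyphenyl)-4-oxo-4H-pyran-2-yl]zinc chloride F1. Iodine converts this into 6-iodo-3-methoxy-2-(3-methoxy-4-triisopropylsilyloxyphenyl)-4H-pyran-4-one F2, which can be purified. Iodine–magnesium exchange with iPrMgCl·LiCl at −78 °C gives the pyranonylmagnesium chloride F3, which is added to 9 at −78 °C in the presence of LaCl3·2LiCl to favour carbonyl addition, giving 11.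

2. Step 9. Closure of the O-methylated ketene onto the electron-poor pyranone double bond may be slower than ketene oligomerisation, so material is lost at the temperature the ring opening needs. The fallback sets out from 11 and returns at 15. It runs the ring expansion on the free carbinol, the most common form of this rearrangement, and distinguishes the two new oxygens afterwards. Heating 11 (degassed toluene, 110 °C, argon) should give the hydroxy dienylketene F4, then the 4a-H diketone F5, and after enolisation 5,8-dihydroxy-7-isopropoxy-3-methoxy-2-(3-methoxy-4-triisopropylsilyloxyphenyl)-4H-chromen-4-one F6. The crude hydroquinone, kept under argon to prevent oxidation to the quinone, is methylated with MeI (1.1 equiv) and K2CO3 in acetone. The 8-OH should react and the chelated 5-OH should not, which gives 15.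

3. Step 10. The Lewis acid may also remove the silyl ether, or dealkylation may be incomplete at the temperature the silyl ether tolerates, leaving mixtures in which 7-OH and 4'-OH are both free. The fallback sets out from 15 and returns at 18, and it drops the protecting-group distinction in favour of the inherent acidity order of the phenols. Treatment of 15 with BCl3 (CH2Cl2, −78 to 0 °C) and then TBAF on the crude should give 5,7-dihydroxy-2-(4-hydroxy-3-methoxyphenyl)-3,8-dimethoxy-4H-chromen-4-one F7. One equivalent of prenyl bromide with KHCO3 in DMF at rt should alkylate mainly the 7-OH, the most acidic phenol (para to the C4 carbonyl). The 4'-OH is less acidic and the 5-OH is chelated, so 18 should result directly, though the selectivity is expected to be only moderate.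

Further compounds
F1 | step 7 | [5-methoxy-6-(3-methoxy-4-triisopropylsilyloxyphenyl)-4-oxo-4H-pyran-2-yl]zinc chloride | COc1cc(-c2oc([Zn]Cl)cc(=O)c2OC)ccc1O[Si](C(C)C)(C(C)C)C(C)C
F2 | step 7 | 6-iodo-3-methoxy-2-(3-methoxy-4-triisopropylsilyloxyphenyl)-4H-pyran-4-one | COc1cc(-c2oc(I)cc(=O)c2OC)ccc1O[Si](C(C)C)(C(C)C)C(C)C
F3 | step 7 | [5-methoxy-6-(3-methoxy-4-triisopropylsilyloxyphenyl)-4-oxo-4H-pyran-2-yl]magnesium chloride | COc1cc(-c2oc([Mg]Cl)cc(=O)c2OC)ccc1O[Si](C(C)C)(C(C)C)C(C)C
F4 | step 9 | hydroxy dienylketene with the ketenyl CH and the pyranonyl group cis | O=C=C/C(OC(C)C)=C(O)\c1cc(=O)c(OC)c(-c2ccc(O[Si](C(C)C)(C(C)C)C(C)C)c(OC)c2)o1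
F5 | step 9 | 8-hydroxy-7-isopropoxy-3-methoxy-2-(3-methoxy-4-triisopropylsilyloxyphenyl)-4aH-chromene-4,5-dione (racemic) | O=C1C=C(OC(C)C)C(O)=C2OC(c3ccc(O[Si](C(C)C)(C(C)C)C(C)C)c(OC)c3)=C(OC)C(=O)C12
F6 | step 9 | 5,8-dihydroxy-7-isopropoxy-3-methoxy-2-(3-methoxy-4-triisopropylsilyloxyphenyl)-4H-chromen-4-one | COc1cc(-c2oc3c(O)c(OC(C)C)cc(O)c3c(=O)c2OC)ccc1O[Si](C(C)C)(C(C)C)C(C)C
F7 | step 10 | 5,7-dihydroxy-2-(4-hydroxy-3-methoxyphenyl)-3,8-dimethoxy-4H-chromen-4-one | COc1cc(-c2oc3c(OC)c(O)cc(O)c3c(=O)c2OC)ccc1O
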